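**Plan**

1. Retrosynthetic cuts: the two silyl ethers and the C7–CH3 bond; then the C5a–C6 ring bond of the cyclohexane, made forwards by 1,2-shift of C5a from C7 to an exocyclic C6–OMs on a cyclopentanol (five- to six-membered ring enlargement); then the C6–CH2 bond of the two-carbon bridge (alkyllithium plus α-silyloxy aldehyde), which joins the halves.
2. Ether half: 2-methylcyclopentane-1,3-dione → side chain (Michael, Wittig) → desymmetrising reduction → epoxidation → oxepane closed cis on the cyclopentane → one-carbon homologation of the ketone to the C7 carbinol aldehyde.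
3. Hydroazulene half: 4,4-dimethylcyclohexenone → conjugate addition → six- to seven-ring enlargement → ketyl–olefin closure of the five-membered ring → enone → Claisen rearrangement plants the bridge at C5'.
4. Stereochemistry: C5a/C9a from the CBS desymmetrisation; C3 from the Shi epoxide; C6 from convex-face dihydroxylation, Felkin–Anh addition and inversion in the shift; C7 from equatorial methyl addition; C3a' from the copper-catalysed addition; C1'/C8a' from the cyclisation; C5' by chirality transfer from the CBS-set C7' carbinol.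
5. Enabling feature: in the cyclopentane (C5a, C7, C8, C9, C9a) the carbinol carbon C7 sits next to the quaternary C5a and carries the exocyclic C6 with a leaving group; the C7–C5a bond can lie anti to C6–O, and the C7 oxygen becomes the ketone that takes the last methyl group.

Key step: step 24

Remark: labels O1–C9a (benzo[b]oxepine numbering) are used for the ether half and C1'–C8a' (azulene numbering) for the hydroazulene half, also in the intermediates leading to them. The target as drawn has a cis-fused oxepane/cyclohexane and a cis-fused hydroazulene. The catalyst enantiomers named are those expected from the usual models; the antipode would be taken if a model failed on these substrates.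

**Ether half**

Step 1
Reactants: 1 2-methylcyclopentane-1,3-dione; 2 acrolein
Product: 3 3-(1-methyl-2,5-dioxocyclopentyl)propanal
Conditions: H2O, rt
Reagents that add atoms: none
Why: Michael addition of the acidic cyclic 1,3-dione to acrolein in water gives the 2,2-disubstituted dione without added base and creates no stereocentre.

Step 2
Reactants: 3 3-(1-methyl-2,5-dioxocyclopentyl)propanal
Product: 4 2-methyl-2-(4-methylpent-3-en-1-yl)cyclopentane-1,3-dione
Conditions: i-PrPPh3I, NaN(SiMe3)2, THF, 0 °C; then 3, −78 °C → rt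
Reagents that add atoms: isopropyltriphenylphosphonium iodide, CC(C)[P+](c1ccccc1)(c1ccccc1)c1ccccc1.[I-]
Why: Wittig olefination by the non-stabilised isopropylidene ylide should be faster at the aldehyde than at the hindered ring ketones and builds the C2=C3 trisubstituted alkene.

Step 3
Reactants: 4 2-methyl-2-(4-methylpent-3-en-1-yl)cyclopentane-1,3-dione
Product: 5 (2R,3R)-3-hydroxy-2-methyl-2-(4-methylpent-3-en-1-yl)cyclopentan-1-one
Conditions: (S)-2-methyl-CBS-oxazaborolidine (20 mol %), catecholborane, toluene/CH2Cl2, −78 °C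
Reagents that add atoms: none
Why: Corey–Bakshi–Shibata desymmetrisation, in which the oxazaborolidine (quaternary carbon as the large group) selects one enantiotopic carbonyl and hydride arrives anti to the longer chain, should set C9a and C5a together with the hydroxyl cis to that chain.

Step 4
Reactants: 5 (2R,3R)-3-hydroxy-2-methyl-2-(4-methylpent-3-en-1-yl)cyclopentan-1-one
Product: 6 (2R,3R)-2-{2-[(2S)-3,3-dimethyloxiran-2-yl]ethyl}-3-hydroxy-2-methylcyclopentan-1-one
Conditions: L-fructose-derived Shi ketone (30 mol %), KHSO5 (Oxone), K2CO3, Bu4NHSO4, MeCN/dimethoxymethane/aq. buffer, 0 °C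
Reagents that add atoms: potassium peroxymonosulfate, [K+].[O-]S(=O)(=O)OO
Why: Shi asymmetric epoxidation (chiral dioxirane, spiro transition state) is reagent-controlled on the trisubstituted alkene and should give the (S)-epoxide that fixes C3, the ketone and free alcohol being tolerated under buffered conditions.

Step 5
Reactants: 6 (2R,3R)-2-{2-[(2S)-3,3-dimethyloxiran-2-yl]ethyl}-3-hydroxy-2-methylcyclopentan-1-one
Product: 7 cis-fused (3S,5aR,8aR)-3-hydroxy-2,2,5a-trimethyloctahydro-6H-cyclopenta[b]oxepin-6-one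
Conditions: (+)-camphorsulfonic acid (10 mol %), (CF3)2CHOH, 0 °C
Reagents that add atoms: none
Why: Acid-catalysed intramolecular epoxide opening in a strongly ionising solvent should lengthen the bond to the tertiary C2, so the C9a hydroxyl attacks C2 (7-endo) with retention at C3 and closes the oxepane cis because oxygen and chain are cis on the cyclopentane.

Step 6
Reactants: 7 cis-fused (3S,5aR,8aR)-3-hydroxy-2,2,5a-trimethyloctahydro-6H-cyclopenta[b]oxepin-6-one
Product: 8 (3S,5aR,8aR)-3-(tert-butyldimethylsilyloxy)-2,2,5a-trimethyloctahydro-6H-cyclopenta[b]oxepin-6-one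
Conditions: TBSOTf, 2,6-lutidine, CH2Cl2, −78 → 0 °C
Reagents that add atoms: tert-butyldimethylsilyl triflate, CC(C)(C)[Si](C)(C)OS(=O)(=O)C(F)(F)F
Why: Silyl triflate silylation protects the hindered secondary C3 hydroxyl for the basic and organometallic steps that follow.

Step 7
Reactants: 8 (3S,5aR,8aR)-3-(tert-butyldimethylsilyloxy)-2,2,5a-trimethyloctahydro-6H-cyclopenta[b]oxepin-6-one
Product: 9 (3S,5aS,8aR)-3-(tert-butyldimethylsilyloxy)-6-(methoxymethylidene)-2,2,5a-trimethyloctahydro-2H-cyclopenta[b]oxepine (E/Z mixture)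
Conditions: MeOCH2PPh3Cl, KOt-Bu, THF, 0 °C → rt
Reagents that add atoms: (methoxymethyl)triphenylphosphonium chloride, COC[P+](c1ccccc1)(c1ccccc1)c1ccccc1.[Cl-]
Why: Wittig methoxymethylenation turns the hindered ketone into the exocyclic enol ether, which brings in the future C6 as one carbon; the alkene geometry does not matter.

Step 8
Reactants: 9 (3S,5aS,8aR)-3-(tert-butyldimethylsilyloxy)-6-(methoxymethylidene)-2,2,5a-trimethyloctahydro-2H-cyclopenta[b]oxepine
Product: 11 (3S,5aR,6R,8aR)-3-(tert-butyldimethylsilyloxy)-6-hydroxy-2,2,5a-trimethyloctahydro-2H-cyclopenta[b]oxepine-6-carbaldehyde, via methyl hemiacetal 10 (not isolated)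
Conditions: OsO4 (2 mol %), N-methylmorpholine N-oxide, acetone/H2O, 0 °C
Reagents that add atoms: N-methylmorpholine N-oxide, C[N+]1([O-])CCOCC1; water, O
Why: Osmium-catalysed dihydroxylation of the electron-rich enol ether should occur on the convex face of the cis-fused bicycle (the face of the angular methyl, away from the oxepane), and loss of methanol from the hemiacetal leaves the aldehyde with the C7 hydroxyl syn to the C5a methyl.

Step 9
Reactants: 11 (3S,5aR,6R,8aR)-3-(tert-butyldimethylsilyloxy)-6-hydroxy-2,2,5a-trimethyloctahydro-2H-cyclopenta[b]oxepine-6-carbaldehyde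
Product: 12 (3S,5aR,6R,8aR)-3-(tert-butyldimethylsilyloxy)-2,2,5a-trimethyl-6-(trimethylsilyloxy)octahydro-2H-cyclopenta[b]oxepine-6-carbaldehyde
Conditions: TMSOTf, 2,6-lutidine, CH2Cl2, −78 °C (crude 11 used at once)
Reagents that add atoms: trimethylsilyl triflate, C[Si](C)(C)OS(=O)(=O)C(F)(F)F
Why: Immediate silylation stops acyloin shift or dimerisation of the α-hydroxy aldehyde and makes the oxygen a non-chelating polar group for the Felkin–Anh addition of step 22.

**Hydroazulene half**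

Step 10
Reactants: 13 4,4-dimethylcyclohex-2-en-1-one; 14 but-3-en-1-ylmagnesium bromide
Product: 16 (S)-{[3-(but-3-en-1-yl)-4,4-dimethylcyclohex-1-en-1-yl]oxy}trimethylsilane, via magnesium enolate 15 (not isolated)
Conditions: CuBr·SMe2 (5 mol %), 1-[2-(diphenylphosphino)ferrocenyl]ethyldicyclohexylphosphine (Josiphos, 6 mol %) of the enantiomeric series that gives (S)-16, t-BuOMe, −78 °C; then TMSCl, Et3N, −78 → 0 °C
Reagents that add atoms: chlorotrimethylsilane, C[Si](C)(C)Cl
Why: Copper-catalysed asymmetric conjugate addition of the Grignard reagent under ligand control sets C3a', and silylation of the magnesium enolate fixes the enol ether regiochemistry for the ring enlargement.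

Step 11
Reactants: 16 (S)-{[3-(but-3-en-1-yl)-4,4-dimethylcyclohex-1-en-1-yl]oxy}trimethylsilane
Product: 17 (5S)-5-(but-3-en-1-yl)-4,4-dimethyl-1-(trimethylsilyloxy)bicyclo[4.1.0]heptane (cyclopropane epimers)
Conditions: Et2Zn, CH2I2 (1.2 equiv), CH2Cl2, 0 °C
Reagents that add atoms: diiodomethane, ICI
Why: Furukawa-type Simmons–Smith cyclopropanation should select the electron-rich silyl enol ether over the terminal alkene, and the new cyclopropane stereocentres are lost in step 12.

Step 12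
Reactants: 17 (5S)-5-(but-3-en-1-yl)-4,4-dimethyl-1-(trimethylsilyloxy)bicyclo[4.1.0]heptane
Product: 19 (S)-4-(but-3-en-1-yl)-5,5-dimethylcyclohept-2-en-1-one, via β-chloro ketone 18 (not isolated)
Conditions: FeCl3 (2.2 equiv), DMF, 0 °C; then NaOAc, MeOH, reflux
Reagents that add atoms: none
Why: Saegusa–Ito ring expansion, in which oxidation of the siloxycyclopropane cleaves the internal bond (six- to seven-membered ring), chlorine transfer gives the β-chloro ketone and acetate eliminates HCl to the cycloheptenone.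

Step 13
Reactants: 19 (S)-4-(but-3-en-1-yl)-5,5-dimethylcyclohept-2-en-1-one
Product: 20 (4S)-4-(but-3-en-1-yl)-5,5,7-trimethylcyclohept-2-en-1-one (C7 epimers)
Conditions: LiN(i-Pr)2, THF, −78 °C; MeI, −78 → 0 °C
Reagents that add atoms: iodomethane, CI
Why: Kinetic deprotonation of the enone at the α' carbon followed by methylation installs the future C6' methyl, and the new stereocentre is erased in step 17.

Step 14
Reactants: 20 (4S)-4-(but-3-en-1-yl)-5,5,7-trimethylcyclohept-2-en-1-one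
Product: 21 (4S)-5,5,7-trimethyl-4-(3-oxobutyl)cyclohept-2-en-1-one (C7 epimers)
Conditions: PdCl2 (10 mol %), CuCl, O2 (1 atm), DMF/H2O, rt
Reagents that add atoms: water, O
Why: Tsuji–Wacker oxidation converts only the terminal alkene into the methyl ketone (Markovnikov hydroxypalladation) and leaves the enone untouched.

Step 15
Reactants: 21 (4S)-5,5,7-trimethyl-4-(3-oxobutyl)cyclohept-2-en-1-one
Product: 22 cis-fused (1S,3aS,8aS)-1-hydroxy-1,4,4,6-tetramethyloctahydroazulen-7(1H)-one (C6 epimers)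
Conditions: SmI2 (2.2 equiv), t-BuOH (2 equiv), HMPA, THF, −78 → 0 °C
Reagents that add atoms: none
Why: Samarium diiodide ketyl–olefin cyclisation, in which the ketyl adds 5-exo to the enone β-carbon from the face of its own tether (cis ring fusion, C8a') and keeps its bulky oxygen anti to the enone chain, should place the C1' hydroxyl cis to H-8a'.

Step 16
Reactants: 22 cis-fused (1S,3aS,8aS)-1-hydroxy-1,4,4,6-tetramethyloctahydroazulen-7(1H)-one
Product: 23 (1S,3aS,8aS)-1,4,4,6-tetramethyl-1-(triethylsilyloxy)octahydroazulen-7(1H)-one (C6 epimers)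
Conditions: TESOTf, 2,6-lutidine, CH2Cl2, −78 °C
Reagents that add atoms: triethylsilyl triflate, CC[Si](CC)(CC)OS(=O)(=O)C(F)(F)F
Why: Silyl triflate silylation protects the tertiary C1' hydroxyl as a triethylsilyl ether that survives the enolisation, Claisen and organolithium steps.

Step 17
Reactants: 23 (1S,3aS,8aS)-1,4,4,6-tetramethyl-1-(triethylsilyloxy)octahydroazulen-7(1H)-one
Product: 25 (1S,3aS,8aS)-1,4,4,6-tetramethyl-1-(triethylsilyloxy)-2,3,3a,4,8,8a-hexahydroazulen-7(1H)-one, via silyl enol ether 24 (not isolated)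
Conditions: TMSCl, NaI, Et3N, MeCN, rt; then Pd(OAc)2 (1.05 equiv), MeCN, rt
Reagents that add atoms: none
Why: Silyl enol ether formation under equilibrating conditions goes towards the more substituted C6', and Saegusa–Ito oxidation then gives the C5'=C6' enone.

Step 18
Reactants: 25 (1S,3aS,8aS)-1,4,4,6-tetramethyl-1-(triethylsilyloxy)-2,3,3a,4,8,8a-hexahydroazulen-7(1H)-one
Product: 26 (1S,3aS,7R,8aS)-1,4,4,6-tetramethyl-1-(triethylsilyloxy)-1,2,3,3a,4,7,8,8a-octahydroazulen-7-ol
Conditions: (S)-2-methyl-CBS-oxazaborolidine (1 equiv), catecholborane, toluene, −78 °C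
Reagents that add atoms: none
Why: CBS 1,2-reduction of the α-methyl enone (alkenyl side as the large group) is reagent-controlled and should give the (7'R) allylic alcohol with its hydroxyl on the face opposite H-3a' and H-8a'.

Step 19
Reactants: 26 (1S,3aS,7R,8aS)-1,4,4,6-tetramethyl-1-(triethylsilyloxy)-1,2,3,3a,4,7,8,8a-octahydroazulen-7-ol
Product: 28 ethyl 2-[(1S,3aS,5R,8aS)-1,4,4,6-tetramethyl-1-(triethylsilyloxy)-1,2,3,3a,4,5,8,8a-octahydroazulen-5-yl]acetate, via ketene acetal 27 (not isolated)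
Conditions: MeC(OEt)3 (10 equiv), EtCO2H (cat.), xylene, 140 °C
Reagents that add atoms: triethyl orthoacetate, CCOC(C)(OCC)OCC
Why: Johnson–Claisen rearrangement is suprafacial, so the CH2CO2Et group arrives at C5' on the face the C7' oxygen leaves, next to the quaternary C4', while the alkene moves to C6'=C7'.

Step 20
Reactants: 28 ethyl 2-[(1S,3aS,5R,8aS)-1,4,4,6-tetramethyl-1-(triethylsilyloxy)-1,2,3,3a,4,5,8,8a-octahydroazulen-5-yl]acetate
Product: 29 2-[(1S,3aS,5R,8aS)-1,4,4,6-tetramethyl-1-(triethylsilyloxy)-1,2,3,3a,4,5,8,8a-octahydroazulen-5-yl]ethan-1-ol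
Conditions: LiAlH4, Et2O, 0 °C
Reagents that add atoms: none
Why: Hydride reduction of the ester gives the primary alcohol and leaves the silyl ether and the trisubstituted alkene intact.

Step 21
Reactants: 29 2-[(1S,3aS,5R,8aS)-1,4,4,6-tetramethyl-1-(triethylsilyloxy)-1,2,3,3a,4,5,8,8a-octahydroazulen-5-yl]ethan-1-ol
Product: 30 (1S,3aS,5R,8aS)-5-(2-iodoethyl)-1,4,4,6-tetramethyl-1-(triethylsilyloxy)-1,2,3,3a,4,5,8,8a-octahydroazulene
Conditions: I2, PPh3, imidazole, CH2Cl2, 0 °C
Reagents that add atoms: iodine, II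
Why: Appel-type iodination converts the unhindered primary alcohol into the iodide under buffered conditions that the silyl ether tolerates.

**Union and completion**

Step 22
Reactants: 30 (1S,3aS,5R,8aS)-5-(2-iodoethyl)-1,4,4,6-tetramethyl-1-(triethylsilyloxy)-1,2,3,3a,4,5,8,8a-octahydroazulene; 12 (3S,5aR,6R,8aR)-3-(tert-butyldimethylsilyloxy)-2,2,5a-trimethyl-6-(trimethylsilyloxy)octahydro-2H-cyclopenta[b]oxepine-6-carbaldehyde
Product: 33 (1S)-1-[(3S,5aR,6R,8aR)-3-(tert-butyldimethylsilyloxy)-6-hydroxy-2,2,5a-trimethyloctahydro-2H-cyclopenta[b]oxepin-6-yl]-3-[(1S,3aS,5R,8aS)-1,4,4,6-tetramethyl-1-(triethylsilyloxy)-1,2,3,3a,4,5,8,8a-octahydroazulen-5-yl]propan-1-ol, via alkyllithium 31 (not isolated), via lithium alkoxide 32 (not isolated)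
Conditions: t-BuLi (2.1 equiv), Et2O, −78 °C; then 12, THF, −78 °C; then K2CO3, MeOH, 0 °C
Reagents that add atoms: none
Why: Iodine–lithium exchange gives the primary alkyllithium, which should add to the α-silyloxy aldehyde under Felkin–Anh control (C–OSi anti to the nucleophile, which passes the C8 methylene and not the quaternary C5a) and so set C6, after which mild methanolysis removes only the trimethylsilyl ether.

Step 23
Reactants: 33 the diol of step 22
Product: 34 (1S)-1-[(3S,5aR,6R,8aR)-3-(tert-butyldimethylsilyloxy)-6-hydroxy-2,2,5a-trimethyloctahydro-2H-cyclopenta[b]oxepin-6-yl]-3-[(1S,3aS,5R,8aS)-1,4,4,6-tetramethyl-1-(triethylsilyloxy)-1,2,3,3a,4,5,8,8a-octahydroazulen-5-yl]propyl methanesulfonate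
Conditions: MsCl, Et3N, CH2Cl2, −20 °C
Reagents that add atoms: methanesulfonyl chloride, CS(=O)(=O)Cl
Why: Sulfonylation through sulfene should occur only at the secondary C6 hydroxyl because the tertiary C7 hydroxyl is too hindered to react.

Step 24
Reactants: 34 the hydroxy mesylate of step 23
Product: 36 (3S,5aS,6S,9aR)-3-(tert-butyldimethylsilyloxy)-2,2,5a-trimethyl-6-{2-[(1S,3aS,5R,8aS)-1,4,4,6-tetramethyl-1-(triethylsilyloxy)-1,2,3,3a,4,5,8,8a-octahydroazulen-5-yl]ethyl}octahydrobenzo[b]oxepin-7(2H)-one, via aluminium alkoxide 35 (not isolated)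
Conditions: Et3Al (3 equiv), CH2Cl2, −78 → 0 °C
Reagents that add atoms: none
Why: Et3Al turns the tertiary alcohol into an aluminium alkoxide that also binds the sulfonate, and the C7–C5a bond, lying antiperiplanar to C6–OMs, migrates to C6 as the mesylate leaves while the oxygen lone pair forms the C7 carbonyl (semipinacol rearrangement of a 2-hydroxy sulfonate). The closest known reaction type is the pinacol-type ring enlargement of cycloalkanols carrying an exocyclic sulfonate or diazonium group, as in steroid D-homoannulation. The cyclohexanone ring (C5a, C6, C7, C8, C9, C9a) is closed by this 1,2-shift of a ring bond, that is by insertion of the exocyclic C6 into the cyclopentane, and not by a polar or radical cyclisation. C6 is set by inversion at the migration terminus (its carbinol configuration comes from step 22) and C5a migrates with retention, so the side chain ends cis to the C5a methyl. The step needs migration of the quaternary C5a instead of the C8 methylene and no oxirane closure; the quaternary carbon is the better migrating group, the reactive rotamer is the least hindered one (side chain between C5a and oxygen, only H-6 facing the ring), and binding of the alkoxide to aluminium should suppress attack of oxygen on C6.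

Step 25
Reactants: 36 the cyclohexanone of step 24
Product: 37 (3S,5aS,6S,7R,9aR)-3-(tert-butyldimethylsilyloxy)-2,2,5a,7-tetramethyl-6-{2-[(1S,3aS,5R,8aS)-1,4,4,6-tetramethyl-1-(triethylsilyloxy)-1,2,3,3a,4,5,8,8a-octahydroazulen-5-yl]ethyl}decahydrobenzo[b]oxepin-7-ol
Conditions: MeLi, CeCl3, THF, −78 °C
Reagents that add atoms: methyllithium, [Li]C
Why: Methylcerium addition avoids enolisation (and so C6 epimerisation) of the hindered ketone and should come along the equatorial direction, anti to the axial C5a methyl that blocks the axial path, giving the axial C7 hydroxyl cis to that methyl and to the C6 side chain.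

Step 26
Reactants: 37 the bis-silyl ether of step 25
Product: 38 (3S,5aS,6S,7R,9aR)-6-{2-[(1S,3aS,5R,8aS)-1-hydroxy-1,4,4,6-tetramethyl-1,2,3,3a,4,5,8,8a-octahydroazulen-5-yl]ethyl}-2,2,5a,7-tetramethyldecahydrobenzo[b]oxepine-3,7-diol
Conditions: Bu4NF (5 equiv), THF, rt → 50 °C
Reagents that add atoms: none
Why: Fluoride cleaves the tertiary triethylsilyl and the secondary tert-butyldimethylsilyl ether without affecting the alkene or the tertiary alcohols and releases the target.

**Compound list**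

1 | 2-methylcyclopentane-1,3-dione | CC1C(=O)CCC1=O | starting material
2 | acrolein | C=CC=O | starting material
3 | 3-(1-methyl-2,5-dioxocyclopentyl)propanal | CC1(CCC=O)C(=O)CCC1=O | intermediate
4 | 2-methyl-2-(4-methylpent-3-en-1-yl)cyclopentane-1,3-dione | CC(C)=CCCC1(C)C(=O)CCC1=O | intermediate
5 | (2R,3R)-3-hydroxy-2-methyl-2-(4-methylpent-3-en-1-yl)cyclopentan-1-one | O=C1CC[C@@H](O)[C@@]1(C)CCC=C(C)C | intermediate
6 | (2R,3R)-2-{2-[(2S)-3,3-dimethyloxiran-2-yl]ethyl}-3-hydroxy-2-methylcyclopentan-1-one | O=C1CC[C@@H](O)[C@@]1(C)CC[C@@H]1OC1(C)C | intermediate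
7 | cis-fused (3S,5aR,8aR)-3-hydroxy-2,2,5a-trimethyloctahydro-6H-cyclopenta[b]oxepin-6-one | O=C1CC[C@H]2OC(C)(C)[C@@H](O)CC[C@@]12C | intermediate
8 | (3S,5aR,8aR)-3-(tert-butyldimethylsilyloxy)-2,2,5a-trimethyloctahydro-6H-cyclopenta[b]oxepin-6-one | O=C1CC[C@H]2OC(C)(C)[C@@H](O[Si](C)(C)C(C)(C)C)CC[C@@]12C | intermediate
9 | (3S,5aS,8aR)-3-(tert-butyldimethylsilyloxy)-6-(methoxymethylidene)-2,2,5a-trimethyloctahydro-2H-cyclopenta[b]oxepine (E/Z mixture) | COC=C1CC[C@H]2OC(C)(C)[C@@H](O[Si](C)(C)C(C)(C)C)CC[C@@]12C | intermediate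
10 | methyl hemiacetal of 11, (3S,5aR,6R,8aR)-3-(tert-butyldimethylsilyloxy)-6-[hydroxy(methoxy)methyl]-2,2,5a-trimethyloctahydro-2H-cyclopenta[b]oxepin-6-ol | COC(O)[C@@]1(O)CC[C@H]2OC(C)(C)[C@@H](O[Si](C)(C)C(C)(C)C)CC[C@@]12C | intermediate
11 | (3S,5aR,6R,8aR)-3-(tert-butyldimethylsilyloxy)-6-hydroxy-2,2,5a-trimethyloctahydro-2H-cyclopenta[b]oxepine-6-carbaldehyde | O=C[C@@]1(O)CC[C@H]2OC(C)(C)[C@@H](O[Si](C)(C)C(C)(C)C)CC[C@@]12C | intermediate
12 | (3S,5aR,6R,8aR)-3-(tert-butyldimethylsilyloxy)-2,2,5a-trimethyl-6-(trimethylsilyloxy)octahydro-2H-cyclopenta[b]oxepine-6-carbaldehyde | O=C[C@@]1(O[Si](C)(C)C)CC[C@H]2OC(C)(C)[C@@H](O[Si](C)(C)C(C)(C)C)CC[C@@]12C | intermediate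
13 | 4,4-dimethylcyclohex-2-en-1-one | CC1(C)C=CC(=O)CC1 | starting material
14 | but-3-en-1-ylmagnesium bromide | C=CCC[Mg]Br | starting material
15 | bromomagnesium (S)-3-(but-3-en-1-yl)-4,4-dimethylcyclohex-1-en-1-olate | Br[Mg]OC1=C[C@H](CCC=C)C(C)(C)CC1 | intermediate
16 | (S)-{[3-(but-3-en-1-yl)-4,4-dimethylcyclohex-1-en-1-yl]oxy}trimethylsilane | C[Si](C)(C)OC1=C[C@H](CCC=C)C(C)(C)CC1 | intermediate
17 | (5S)-5-(but-3-en-1-yl)-4,4-dimethyl-1-(trimethylsilyloxy)bicyclo[4.1.0]heptane (cyclopropane epimers) | C[Si](C)(C)OC12CC1[C@H](CCC=C)C(C)(C)CC2 | intermediate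
18 | (4R)-4-(but-3-en-1-yl)-3-chloro-5,5-dimethylcycloheptan-1-one (C3 epimers) | O=C1CC(Cl)[C@H](CCC=C)C(C)(C)CC1 | intermediate
19 | (S)-4-(but-3-en-1-yl)-5,5-dimethylcyclohept-2-en-1-one | O=C1C=C[C@H](CCC=C)C(C)(C)CC1 | intermediate
20 | (4S)-4-(but-3-en-1-yl)-5,5,7-trimethylcyclohept-2-en-1-one (C7 epimers) | O=C1C=C[C@H](CCC=C)C(C)(C)CC1C | intermediate
21 | (4S)-5,5,7-trimethyl-4-(3-oxobutyl)cyclohept-2-en-1-one (C7 epimers) | O=C1C=C[C@H](CCC(C)=O)C(C)(C)CC1C | intermediate
22 | cis-fused (1S,3aS,8aS)-1-hydroxy-1,4,4,6-tetramethyloctahydroazulen-7(1H)-one (C6 epimers) | CC1C(=O)C[C@H]2[C@H](CC[C@]2(C)O)C(C)(C)C1 | intermediate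
23 | (1S,3aS,8aS)-1,4,4,6-tetramethyl-1-(triethylsilyloxy)octahydroazulen-7(1H)-one (C6 epimers) | CC1C(=O)C[C@H]2[C@H](CC[C@]2(C)O[Si](CC)(CC)CC)C(C)(C)C1 | intermediate
24 | (1S,3aS,8aS)-1,4,4,6-tetramethyl-1-(triethylsilyloxy)-7-(trimethylsilyloxy)-1,2,3,3a,4,5,8,8a-octahydroazulene | CC1=C(O[Si](C)(C)C)C[C@H]2[C@H](CC[C@]2(C)O[Si](CC)(CC)CC)C(C)(C)C1 | intermediate
25 | (1S,3aS,8aS)-1,4,4,6-tetramethyl-1-(triethylsilyloxy)-2,3,3a,4,8,8a-hexahydroazulen-7(1H)-one | CC=1C(=O)C[C@H]2[C@H](CC[C@]2(C)O[Si](CC)(CC)CC)C(C)(C)C=1 | intermediate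
26 | (1S,3aS,7R,8aS)-1,4,4,6-tetramethyl-1-(triethylsilyloxy)-1,2,3,3a,4,7,8,8a-octahydroazulen-7-ol | CC=1[C@H](O)C[C@H]2[C@H](CC[C@]2(C)O[Si](CC)(CC)CC)C(C)(C)C=1 | intermediate
27 | 7-O-(1-ethoxyvinyl) ether of 26 (ketene acetal) | CC=1[C@H](OC(=C)OCC)C[C@H]2[C@H](CC[C@]2(C)O[Si](CC)(CC)CC)C(C)(C)C=1 | intermediate
28 | ethyl 2-[(1S,3aS,5R,8aS)-1,4,4,6-tetramethyl-1-(triethylsilyloxy)-1,2,3,3a,4,5,8,8a-octahydroazulen-5-yl]acetate | CC1=CC[C@H]2[C@H](CC[C@]2(C)O[Si](CC)(CC)CC)C(C)(C)[C@@H]1CC(=O)OCC | intermediate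
29 | 2-[(1S,3aS,5R,8aS)-1,4,4,6-tetramethyl-1-(triethylsilyloxy)-1,2,3,3a,4,5,8,8a-octahydroazulen-5-yl]ethan-1-ol | CC1=CC[C@H]2[C@H](CC[C@]2(C)O[Si](CC)(CC)CC)C(C)(C)[C@@H]1CCO | intermediate
30 | (1S,3aS,5R,8aS)-5-(2-iodoethyl)-1,4,4,6-tetramethyl-1-(triethylsilyloxy)-1,2,3,3a,4,5,8,8a-octahydroazulene | CC1=CC[C@H]2[C@H](CC[C@]2(C)O[Si](CC)(CC)CC)C(C)(C)[C@@H]1CCI | intermediate
31 | 2-[(1S,3aS,5R,8aS)-1,4,4,6-tetramethyl-1-(triethylsilyloxy)-1,2,3,3a,4,5,8,8a-octahydroazulen-5-yl]ethyllithium | CC1=CC[C@H]2[C@H](CC[C@]2(C)O[Si](CC)(CC)CC)C(C)(C)[C@@H]1CC[Li] | intermediate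
32 | lithium alkoxide of the adduct, C7–O–SiMe3 still in place | CC1=CC[C@H]2[C@H](CC[C@]2(C)O[Si](CC)(CC)CC)C(C)(C)[C@@H]1CC[C@H](O[Li])[C@@]1(O[Si](C)(C)C)CC[C@H]2OC(C)(C)[C@@H](O[Si](C)(C)C(C)(C)C)CC[C@@]12C | intermediate
33 | (1S)-1-[(3S,5aR,6R,8aR)-3-(tert-butyldimethylsilyloxy)-6-hydroxy-2,2,5a-trimethyloctahydro-2H-cyclopenta[b]oxepin-6-yl]-3-[(1S,3aS,5R,8aS)-1,4,4,6-tetramethyl-1-(triethylsilyloxy)-1,2,3,3a,4,5,8,8a-octahydroazulen-5-yl]propan-1-ol | CC1=CC[C@H]2[C@H](CC[C@]2(C)O[Si](CC)(CC)CC)C(C)(C)[C@@H]1CC[C@H](O)[C@@]1(O)CC[C@H]2OC(C)(C)[C@@H](O[Si](C)(C)C(C)(C)C)CC[C@@]12C | intermediate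
34 | methanesulfonate of 33 at the secondary (C6) hydroxyl | CC1=CC[C@H]2[C@H](CC[C@]2(C)O[Si](CC)(CC)CC)C(C)(C)[C@@H]1CC[C@H](OS(C)(=O)=O)[C@@]1(O)CC[C@H]2OC(C)(C)[C@@H](O[Si](C)(C)C(C)(C)C)CC[C@@]12C | intermediate
35 | diethylaluminium alkoxide of 34 at the tertiary (C7) oxygen | CC1=CC[C@H]2[C@H](CC[C@]2(C)O[Si](CC)(CC)CC)C(C)(C)[C@@H]1CC[C@H](OS(C)(=O)=O)[C@@]1(O[Al](CC)CC)CC[C@H]2OC(C)(C)[C@@H](O[Si](C)(C)C(C)(C)C)CC[C@@]12C | intermediate
36 | (3S,5aS,6S,9aR)-3-(tert-butyldimethylsilyloxy)-2,2,5a-trimethyl-6-{2-[(1S,3aS,5R,8aS)-1,4,4,6-tetramethyl-1-(triethylsilyloxy)-1,2,3,3a,4,5,8,8a-octahydroazulen-5-yl]ethyl}octahydrobenzo[b]oxepin-7(2H)-one | CC1=CC[C@H]2[C@H](CC[C@]2(C)O[Si](CC)(CC)CC)C(C)(C)[C@@H]1CC[C@H]1[C@]2(C)CC[C@H](O[Si](C)(C)C(C)(C)C)C(C)(C)O[C@@H]2CCC1=O | intermediate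
37 | (3S,5aS,6S,7R,9aR)-3-(tert-butyldimethylsilyloxy)-2,2,5a,7-tetramethyl-6-{2-[(1S,3aS,5R,8aS)-1,4,4,6-tetramethyl-1-(triethylsilyloxy)-1,2,3,3a,4,5,8,8a-octahydroazulen-5-yl]ethyl}decahydrobenzo[b]oxepin-7-ol | CC1=CC[C@H]2[C@H](CC[C@]2(C)O[Si](CC)(CC)CC)C(C)(C)[C@@H]1CC[C@H]1[C@]2(C)CC[C@H](O[Si](C)(C)C(C)(C)C)C(C)(C)O[C@@H]2CC[C@@]1(C)O | intermediate
38 | (3S,5aS,6S,7R,9aR)-6-{2-[(1S,3aS,5R,8aS)-1-hydroxy-1,4,4,6-tetramethyl-1,2,3,3a,4,5,8,8a-octahydroazulen-5-yl]ethyl}-2,2,5a,7-tetramethyldecahydrobenzo[b]oxepine-3,7-diol | CC1=CC[C@H]2[C@H](CC[C@]2(C)O)C(C)(C)[C@@H]1CC[C@H]1[C@]2(C)CC[C@H](O)C(C)(C)O[C@@H]2CC[C@@]1(C)O | target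

**Step count and risks**

Total steps: 26. Longest linear sequence: 17 (steps 10–21, then 22–26).

Steps most likely to fail:

1. Step 24. The C8 methylene may migrate in place of the quaternary C5a, or the tertiary oxygen may close an oxirane onto C6, or the mesylate may eliminate before the shift. The fallback is a Tiffeneau–Demjanov ring enlargement. It sets out from aldehyde 12 and iodide 30 and returns at ketone 36. Aldehyde 12 is condensed with (S)-tert-butanesulfinamide (CuSO4, CH2Cl2) to the N-sulfinyl aldimine F1. The alkyllithium made from 30 (t-BuLi, Et2O, −78 °C) adds to it to give the sulfinamide adduct F2, in which C6 is set by the auxiliary. HCl in MeOH at 0 °C removes the sulfinyl group and the trimethylsilyl ether and, after neutralisation with NaHCO3, gives the amino alcohol F3. NaNO2 in aqueous acetic acid at 0 °C then forms the C6 diazonium ion, which leaves as the anti C7–C5a bond migrates, giving 36.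

2. Step 5. The C9a hydroxyl may attack the secondary epoxide carbon C3 (6-exo), which would give a tetrahydropyran with a tertiary carbinol in place of the oxepane. The fallback sets out from epoxide 6 and returns at 7. TMSOTf and DBU (toluene, −78 → 0 °C) open the epoxide at the tertiary carbon with loss of a methyl proton; K2CO3 in MeOH then removes the silyl groups and gives the isopropenyl carbinol (2R,3R)-3-hydroxy-2-[(3S)-3-hydroxy-4-methylpent-4-en-1-yl]-2-methylcyclopentan-1-one F4. Hg(OCOCF3)2 in CH2Cl2 at 0 °C brings about alkoxymercuration, in which the C9a hydroxyl can add only to the tertiary alkene carbon, giving the organomercurial F5. Reduction with n-Bu3SnH (THF, rt), which spares the ketone, gives 7.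

3. Step 22. Lithium chelation between the aldehyde and the α-oxygen may erode the Felkin–Anh preference and give the C6 epimer, whose mesylate would favour migration of C8. The fallback sets out from 33 (as the epimer mixture) and returns at 33. Parikh–Doering oxidation (SO3·pyridine, DMSO, i-Pr2NEt, 0 °C) of the secondary carbinol gives the α-hydroxy ketone F6. Zn(BH4)2 in Et2O at −20 °C reduces it under chelation control, with zinc bridging the carbonyl and the tertiary hydroxyl and hydride entering from the side of the C8 methylene, which returns 33 as the single C6 epimer.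

**Further compounds**

F1 | step 24 | (S)-N-{[(3S,5aR,6R,8aR)-3-(tert-butyldimethylsilyloxy)-2,2,5a-trimethyl-6-(trimethylsilyloxy)octahydro-2H-cyclopenta[b]oxepin-6-yl]methylidene}-2-methylpropane-2-sulfinamide | CC(C)(C)[S@](=O)N=C[C@@]1(O[Si](C)(C)C)CC[C@H]2OC(C)(C)[C@@H](O[Si](C)(C)C(C)(C)C)CC[C@@]12C
F2 | step 24 | sulfinamide adduct of F1 with the side chain of 30 (C6 amine carbon as in 33) | CC1=CC[C@H]2[C@H](CC[C@]2(C)O[Si](CC)(CC)CC)C(C)(C)[C@@H]1CC[C@H](N[S@@](=O)C(C)(C)C)[C@@]1(O[Si](C)(C)C)CC[C@H]2OC(C)(C)[C@@H](O[Si](C)(C)C(C)(C)C)CC[C@@]12C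
F3 | step 24 | amino alcohol, the analogue of 33 with NH2 in place of the secondary OH | CC1=CC[C@H]2[C@H](CC[C@]2(C)O[Si](CC)(CC)CC)C(C)(C)[C@@H]1CC[C@H](N)[C@@]1(O)CC[C@H]2OC(C)(C)[C@@H](O[Si](C)(C)C(C)(C)C)CC[C@@]12C
F4 | step 5 | (2R,3R)-3-hydroxy-2-[(3S)-3-hydroxy-4-methylpent-4-en-1-yl]-2-methylcyclopentan-1-one | O=C1CC[C@@H](O)[C@@]1(C)CC[C@H](O)C(C)=C
F5 | step 5 | {[(3S,5aR,8aR)-3-hydroxy-2,5a-dimethyl-6-oxooctahydro-2H-cyclopenta[b]oxepin-2-yl]methyl}mercury trifluoroacetate (C2 epimers) | O=C1CC[C@H]2OC(C)(C[Hg]OC(=O)C(F)(F)F)[C@@H](O)CC[C@@]12C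
F6 | step 22 | 1-[(3S,5aR,6R,8aR)-3-(tert-butyldimethylsilyloxy)-6-hydroxy-2,2,5a-trimethyloctahydro-2H-cyclopenta[b]oxepin-6-yl]-3-[(1S,3aS,5R,8aS)-1,4,4,6-tetramethyl-1-(triethylsilyloxy)-1,2,3,3a,4,5,8,8a-octahydroazulen-5-yl]propan-1-one | CC1=CC[C@H]2[C@H](CC[C@]2(C)O[Si](CC)(CC)CC)C(C)(C)[C@@H]1CCC(=O)[C@@]1(O)CC[C@H]2OC(C)(C)[C@@H](O[Si](C)(C)C(C)(C)C)CC[C@@]12C
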